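**Plan**

- Numbering: C1 = Me2C(OH), C2 = CH(OH), then along the chain to C12 = CH2 on the furan; the carboxyls sit on C5 and C9.
- Retrosynthetic cuts, in order: the two C1–CH3 bonds (Grignard on a C1 acyl group), C3–C4 (decarboxylative radical SN2′ allylation), C5–C6 (Morita–Baylis–Hillman), C9=C10 (Wittig), C8–C9 (ylide allylation), furan–C12 (oxetane opening).
- Enabling feature: C3–C4 is the allylic bond of the C5=C6 2-alkylidene ester, which is what SN2′ attack on a Morita–Baylis–Hillman acetate leaves behind. C1–C3 with the C2 hydroxyl are carbons 1–3 of (R)-malic acid, whose fourth carbon leaves as CO2. The only ring, the furan, is bought.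
- Forward: furan → C10–C12 aldehyde → Wittig (C9=C10) → C6 aldehyde → C4–C6 acrylate acetate → radical coupling with the malic dioxolanone acid (C3–C4, C5=C6) → double methylation at C1 → saponification. No ring is formed.
- Stereochemistry: C2 (R) comes unchanged from D-malic acid; C9=C10 (E) from the stabilised-ylide Wittig; C5=C6 (E) from the elimination in the key step.

Key step: step 10

Remark: alcohol 17 and acetate 18 are carried as racemates at C6, because this centre becomes sp2 in step 10.

Step 1
Reactants: 1 D-malic acid [(R)-2-hydroxybutanedioic acid]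
Product: 2 2-[(4R)-2,2-dimethyl-5-oxo-1,3-dioxolan-4-yl]acetic acid
Conditions: 2,2-dimethoxypropane, p-TsOH·H2O (cat.), rt
Reagents that add atoms: 2,2-dimethoxypropane, COC(C)(C)OC
Why: Acid-catalysed transketalisation engages the α-hydroxy acid unit as the five-membered 1,3-dioxolan-4-one, favoured over the six-membered alternative, so the distal CH2CO2H stays free and the configuration of D-malic acid is not touched.

Step 2
Reactants: 3 3-bromofuran; 4 oxetane
Product: 6 3-(furan-3-yl)propan-1-ol, via furan-3-yllithium 5 (not isolated)
Conditions: n-BuLi, THF, −78 °C; then oxetane, BF3·OEt2, −78 °C; aq. NaHCO3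
Reagents that add atoms: none
Why: Bromine–lithium exchange at −78 °C gives the 3-lithiofuran, which opens the BF3-activated oxetane by SN2 attack at carbon before it can isomerise to the 2-lithio isomer (Lewis-acid-assisted oxetane opening).

Step 3
Reactants: 6 3-(furan-3-yl)propan-1-ol
Product: 7 3-(furan-3-yl)propanal
Conditions: Dess–Martin periodinane, CH2Cl2, 0 °C → rt
Reagents that add atoms: none
Why: Dess–Martin oxidation stops at the aldehyde, and its mild non-aqueous conditions should leave the electron-rich furan alone.

Step 4
Reactants: 8 methyl 2-(triphenyl-λ5-phosphanylidene)acetate; 9 allyl bromide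
Product: 11 methyl 2-(triphenyl-λ5-phosphanylidene)pent-4-enoate, via phosphonium bromide 10 (not isolated)
Conditions: CHCl3, reflux; then aq. NaOH, CH2Cl2, rt
Reagents that add atoms: none
Why: SN2 C-allylation of the ester-stabilised ylide gives the phosphonium salt, whose remaining α-proton is removed by aqueous hydroxide to give the α-allyl stabilised ylide (ylide alkylation).

Step 5
Reactants: 7 3-(furan-3-yl)propanal; 11 methyl 2-(triphenyl-λ5-phosphanylidene)pent-4-enoate
Product: 12 methyl (2E)-5-(furan-3-yl)-2-(prop-2-en-1-yl)pent-2-enoate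
Conditions: toluene, 90 °C
Reagents that add atoms: none
Why: Wittig olefination with an α-substituted ester-stabilised ylide is expected to place the C11 chain trans to the ester, giving the E enoate at C9=C10.

Step 6
Reactants: 12 methyl (2E)-5-(furan-3-yl)-2-(prop-2-en-1-yl)pent-2-enoate
Product: 14 methyl (2E)-5-(furan-3-yl)-2-(3-hydroxypropyl)pent-2-enoate, via alkylborane 13 (not isolated)
Conditions: 9-BBN, THF, 0 °C → rt; then NaBO3·4H2O, THF/H2O, rt
Reagents that add atoms: sodium perborate, [Na+].[Na+].O[B-]1(O)OO[B-](O)(O)OO1
Why: Brown hydroboration with bulky 9-BBN should take only the monosubstituted alkene and put boron on its terminus, leaving the trisubstituted electron-poor enoate, the ester and the furan alone, and perborate oxidises the C–B bond without hydrolysing the ester.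

Step 7
Reactants: 14 methyl (2E)-5-(furan-3-yl)-2-(3-hydroxypropyl)pent-2-enoate
Product: 15 methyl (2E)-5-(furan-3-yl)-2-(3-oxopropyl)pent-2-enoate
Conditions: Dess–Martin periodinane, CH2Cl2, 0 °C → rt
Reagents that add atoms: none
Why: Dess–Martin oxidation of the primary alcohol should give the aldehyde without isomerising the enoate or touching the furan.

Step 8
Reactants: 15 methyl (2E)-5-(furan-3-yl)-2-(3-oxopropyl)pent-2-enoate; 16 methyl acrylate
Product: 17 dimethyl (2E)-2-[3-(furan-3-yl)propylidene]-5-hydroxy-6-methylideneheptanedioate (racemic at C5 of the heptanedioate)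
Conditions: DABCO (cat.), methyl acrylate (excess), MeOH, rt
Reagents that add atoms: none
Why: Morita–Baylis–Hillman reaction, in which DABCO adds to methyl acrylate, the ammonium enolate attacks the unhindered aliphatic aldehyde and the amine is expelled, while the trisubstituted enoate already present is too hindered to act as acceptor; the new carbinol centre forms as a racemate.

Step 9
Reactants: 17 dimethyl (2E)-2-[3-(furan-3-yl)propylidene]-5-hydroxy-6-methylideneheptanedioate
Product: 18 dimethyl (2E)-5-acetoxy-2-[3-(furan-3-yl)propylidene]-6-methylideneheptanedioate (racemic)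
Conditions: Ac2O, pyridine, DMAP (cat.), CH2Cl2, 0 °C
Reagents that add atoms: acetic anhydride, CC(=O)OC(C)=O
Why: Pyridine/DMAP-mediated O-acylation of the secondary allylic alcohol, run cold and briefly so that the acetate does not migrate SN2′ to the primary allylic position.

Step 10
Reactants: 2 2-[(4R)-2,2-dimethyl-5-oxo-1,3-dioxolan-4-yl]acetic acid (1.5 equiv); 18 dimethyl (2E)-5-acetoxy-2-[3-(furan-3-yl)propylidene]-6-methylideneheptanedioate
Product: 19 dimethyl (2E,6E)-2-{2-[(4R)-2,2-dimethyl-5-oxo-1,3-dioxolan-4-yl]ethyl}-6-[3-(furan-3-yl)propylidene]hept-2-enedioate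
Conditions: Ir[dF(CF3)ppy]2(dtbbpy)PF6 (2 mol%), K2HPO4 (0.3 equiv), degassed DMF, blue LEDs (450 nm), rt
Reagents that add atoms: none
Why: The excited Ir(III) complex oxidises the carboxylate of 2, CO2 is lost, and the primary C3 radical adds to the unsubstituted methylidene carbon C4 of 18 (Giese addition) to form C3–C4; the tertiary α-ester radical at C5 is then reduced by Ir(II) to the ester enolate, which expels acetate from C6 (E1cB) to create C5=C6 and close the catalytic cycle, the released acetate deprotonating the next molecule of 2. The closest known reaction type is the photoredox decarboxylative radical addition–elimination (radical SN2′ allylation) of carboxylic acids with Morita–Baylis–Hillman acetates. No ring closes and no stereocentre is made: C2 keeps the malic acid configuration because the radical sits on the neighbouring non-stereogenic CH2, and racemic C6 becomes sp2. The step needs site selectivity, which the substrate supplies because the nucleophilic primary radical prefers the β-unsubstituted acrylate terminus over the β-substituted C9=C10 enoate, the furan and the trisubstituted product. It also needs E geometry, which should follow from the elimination conformer that turns the C7 chain away from the enolate oxygens (allylic strain), so the chain ends trans to the ester. Strict exclusion of oxygen keeps singlet oxygen away from the furan.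

Step 11
Reactants: 19 dimethyl (2E,6E)-2-{2-[(4R)-2,2-dimethyl-5-oxo-1,3-dioxolan-4-yl]ethyl}-6-[3-(furan-3-yl)propylidene]hept-2-enedioate
Product: 21 dimethyl (2E,6E)-2-[(3R)-3,4-dihydroxy-4-methylpentyl]-6-[3-(furan-3-yl)propylidene]hept-2-enedioate, via hydroxy ketone 20 (not isolated)
Conditions: MeMgBr (3.3 equiv), THF, −78 → −30 °C; aq. NH4Cl
Reagents that add atoms: methylmagnesium bromide, C[Mg]Br
Why: Grignard addition to the 1,3-dioxolan-4-one, whose acetal-activated, α-oxygenated acyl carbon should be far more electrophilic at low temperature than the two α-branched conjugated methyl esters; the first methyl expels acetone to leave the chelated α-oxido ketone 20, which takes the second methyl, and since both new groups at C1 are methyl no stereocentre is created and C2 is retained.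

Step 12
Reactants: 21 dimethyl (2E,6E)-2-[(3R)-3,4-dihydroxy-4-methylpentyl]-6-[3-(furan-3-yl)propylidene]hept-2-enedioate
Product: 22 (2E,6E)-2-[(3R)-3,4-dihydroxy-4-methylpentyl]-6-[3-(furan-3-yl)propylidene]hept-2-enedioic acid (CNP0223220.1)
Conditions: LiOH, THF/MeOH/H2O, rt → 40 °C; then 1 M HCl to pH 3, 0 °C
Reagents that add atoms: lithium hydroxide, [Li+].[OH-]
Why: Saponification (BAc2) of the two hindered conjugated methyl esters with excess hydroxide, in which no centre can epimerise and the E geometry is the thermodynamic one; brief cold acidification to pH 3 should spare the furan and the tertiary carbinol.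

**Compound list**

1 | D-malic acid, (R)-2-hydroxybutanedioic acid | OC(=O)[C@H](O)CC(=O)O | starting material
2 | 2-[(4R)-2,2-dimethyl-5-oxo-1,3-dioxolan-4-yl]acetic acid | CC1(C)O[C@H](CC(=O)O)C(=O)O1 | intermediate
3 | 3-bromofuran | Brc1ccoc1 | starting material
4 | oxetane | C1COC1 | starting material
5 | furan-3-yllithium | [Li]c1ccoc1 | intermediate
6 | 3-(furan-3-yl)propan-1-ol | OCCCc1ccoc1 | intermediate
7 | 3-(furan-3-yl)propanal | O=CCCc1ccoc1 | intermediate
8 | methyl 2-(triphenyl-λ5-phosphanylidene)acetate | COC(=O)C=P(c1ccccc1)(c1ccccc1)c1ccccc1 | starting material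
9 | allyl bromide (3-bromoprop-1-ene) | C=CCBr | starting material
10 | (1-methoxy-1-oxopent-4-en-2-yl)triphenylphosphonium bromide | COC(=O)C(CC=C)[P+](c1ccccc1)(c1ccccc1)c1ccccc1.[Br-] | intermediate
11 | methyl 2-(triphenyl-λ5-phosphanylidene)pent-4-enoate | COC(=O)C(CC=C)=P(c1ccccc1)(c1ccccc1)c1ccccc1 | intermediate
12 | methyl (2E)-5-(furan-3-yl)-2-(prop-2-en-1-yl)pent-2-enoate | C=CC/C(=C\CCc1ccoc1)C(=O)OC | intermediate
13 | methyl (2E)-2-[3-(9-borabicyclo[3.3.1]nonan-9-yl)propyl]-5-(furan-3-yl)pent-2-enoate | B1(CCC/C(=C\CCc3ccoc3)C(=O)OC)C2CCCC1CCC2 | intermediate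
14 | methyl (2E)-5-(furan-3-yl)-2-(3-hydroxypropyl)pent-2-enoate | OCCC/C(=C\CCc1ccoc1)C(=O)OC | intermediate
15 | methyl (2E)-5-(furan-3-yl)-2-(3-oxopropyl)pent-2-enoate | O=CCC/C(=C\CCc1ccoc1)C(=O)OC | intermediate
16 | methyl acrylate | C=CC(=O)OC | starting material
17 | dimethyl (2E)-2-[3-(furan-3-yl)propylidene]-5-hydroxy-6-methylideneheptanedioate, racemic at the carbinol carbon | C=C(C(=O)OC)C(O)CC/C(=C\CCc1ccoc1)C(=O)OC | intermediate
18 | dimethyl (2E)-5-acetoxy-2-[3-(furan-3-yl)propylidene]-6-methylideneheptanedioate, racemic at the acetoxy carbon | C=C(C(=O)OC)C(OC(C)=O)CC/C(=C\CCc1ccoc1)C(=O)OC | intermediate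
19 | dimethyl (2E,6E)-2-{2-[(4R)-2,2-dimethyl-5-oxo-1,3-dioxolan-4-yl]ethyl}-6-[3-(furan-3-yl)propylidene]hept-2-enedioate | CC1(C)O[C@H](CC/C(=C\CC/C(=C\CCc2ccoc2)C(=O)OC)C(=O)OC)C(=O)O1 | intermediate
20 | dimethyl (2E,6E)-2-[(3R)-3-hydroxy-4-oxopentyl]-6-[3-(furan-3-yl)propylidene]hept-2-enedioate (present as its magnesium alkoxide) | CC(=O)[C@H](O)CC/C(=C\CC/C(=C\CCc1ccoc1)C(=O)OC)C(=O)OC | intermediate
21 | dimethyl (2E,6E)-2-[(3R)-3,4-dihydroxy-4-methylpentyl]-6-[3-(furan-3-yl)propylidene]hept-2-enedioate | CC(C)(O)[C@H](O)CC/C(=C\CC/C(=C\CCc1ccoc1)C(=O)OC)C(=O)OC | intermediate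
22 | (2E,6E)-2-[(3R)-3,4-dihydroxy-4-methylpentyl]-6-[3-(furan-3-yl)propylidene]hept-2-enedioic acid | CC(C)(O)[C@H](O)CC/C(=C\CC/C(=C\CCc1ccoc1)C(=O)O)C(=O)O | target

**Count**

Total steps: 12. Longest linear sequence: 10 steps (3-bromofuran to 22: steps 2, 3, 5, 6, 7, 8, 9, 10, 11, 12).

**Steps most likely to fail**

Step 10. Oxidation of an unactivated primary carboxylate by the excited photocatalyst may be too slow to compete with back electron transfer. The free carboxylate or acetate may also open the activated dioxolanone during a long irradiation. The fallback sets out from acid 2. Esterification with N-hydroxyphthalimide (DIC, cat. DMAP, CH2Cl2, 0 °C) should give the redox-active ester 1,3-dioxoisoindolin-2-yl 2-[(4R)-2,2-dimethyl-5-oxo-1,3-dioxolan-4-yl]acetate F1. This is fragmented reductively (Ru(bpy)3(PF6)2 cat., Hantzsch ester, blue LEDs, CH2Cl2, no amine base) in the presence of acetate 18. The same C3 radical then arises by loss of CO2 and phthalimide, independent of the carboxylate oxidation potential and with no carboxylate in solution, and addition, reduction and acetate loss rejoin the route at 19.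

Step 11. Once the excess reagent and the warming needed for full conversion are applied, 1,2-addition of the Grignard reagent to the C5 and C9 methyl esters may compete. The fallback sets out from acid 2 and moves the methylation ahead of the coupling, where no other ester is present.
- Excess MeMgBr (THF, −78 → 0 °C, the acid being masked in situ as its magnesium carboxylate) and acidic work-up should give the hydroxy lactone (4R)-4-hydroxy-5,5-dimethyloxolan-2-one F2.
- Acid-catalysed methanolysis in the presence of 2,2-dimethoxypropane (MeOH, CSA) traps the open form as methyl 2-[(4R)-2,2,5,5-tetramethyl-1,3-dioxolan-4-yl]acetate F3.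
- LiOH gives 2-[(4R)-2,2,5,5-tetramethyl-1,3-dioxolan-4-yl]acetic acid F4.
- Coupling of this acid with 18 under the conditions of step 10 gives dimethyl (2E,6E)-2-{2-[(4R)-2,2,5,5-tetramethyl-1,3-dioxolan-4-yl]ethyl}-6-[3-(furan-3-yl)propylidene]hept-2-enedioate F5.
- Mild acetal hydrolysis (PPTS, MeOH, rt) releases the diol and rejoins the route at 21.

Step 8. The amine-catalysed coupling of an enolisable aliphatic aldehyde with methyl acrylate is slow, and aldol self-condensation of 15 or acrylate oligomerisation may outrun it. The fallback sets out from aldehyde 15 and replaces the catalytic reaction by a stoichiometric α-metallated acrylate. Hydroalumination of methyl propiolate with DIBAL-H in the presence of N-methylmorpholine N-oxide (THF, 0 °C) gives the [1-(methoxycarbonyl)vinyl]aluminium reagent. This should add to the aldehyde of 15 much faster than the amine-catalysed reaction and returns the same alcohol 17; no compound outside the list arises (entry F0).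

Further compounds
F1 | step 10 | 1,3-dioxoisoindolin-2-yl 2-[(4R)-2,2-dimethyl-5-oxo-1,3-dioxolan-4-yl]acetate | CC1(C)O[C@H](CC(=O)ON2C(=O)c3ccccc3C2=O)C(=O)O1
F2 | step 11 | (4R)-4-hydroxy-5,5-dimethyloxolan-2-one | CC1(C)[C@H](O)CC(=O)O1
F3 | step 11 | methyl 2-[(4R)-2,2,5,5-tetramethyl-1,3-dioxolan-4-yl]acetate | CC1(C)O[C@H](CC(=O)OC)C(C)(C)O1
F4 | step 11 | 2-[(4R)-2,2,5,5-tetramethyl-1,3-dioxolan-4-yl]acetic acid | CC1(C)O[C@H](CC(=O)O)C(C)(C)O1
F5 | step 11 | dimethyl (2E,6E)-2-{2-[(4R)-2,2,5,5-tetramethyl-1,3-dioxolan-4-yl]ethyl}-6-[3-(furan-3-yl)propylidene]hept-2-enedioate | CC1(C)O[C@H](CC/C(=C\CC/C(=C\CCc2ccoc2)C(=O)OC)C(=O)OC)C(C)(C)O1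
F0 | step 8 | none | none
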